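**Plan**

1. Atom labels used below: cyclohexane C1 (bears =CH2), C2 and C3 (ring fusion), C4 (i-Pr), C5 (CH2), C6 (O-acyl); cyclopentanone C7 (ethylidene carbon, on C3), C8 (C=O), C9 (O-acyl, on C2).
2. Retrosynthetic cuts, in order: C7–C8 (alkyne hydroacylation of a C8 aldehyde onto a C7≡C–CH3 group), the two ester C–O bonds, the exocyclic C1=CH2 (sulfoxide elimination), then C1–C2 and C3–C4 together (Diels–Alder).
3. Enabling feature: O9 and C7 lie 1,4 across the ring-fusion bond C2–C3, so C9–O9–C7(=O) can be tied up as a butenolide whose alkene is C2=C3 and whose CH2O arm is C8; the C6 oxygen next to C1 makes C4=C5–C6(OSi)=C1 a 2-silyloxy diene.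
4. Forward: diene (3 steps) plus (S)-butenolide give the cyclohexene ring first, carrying a temporary lactone; the lactone is reduced and homologated to the propynyl group with epimerisation at C3; esters, C6 reduction and C1=CH2 follow; the cyclopentanone is closed last.
5. Stereochemistry: C9 from the chiral pool; C2 and C4 from the cycloaddition (anti to CH2O, endo); C3 by equilibration at the aldehyde stage (trans ring fusion); C6 by equatorial hydride attack; E-ethylidene by syn hydroacylation; the acyl stereocentre from (R)-2-methylbutanoic acid.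

Key step: step 5

Remark: compounds 1, 5, 12 and 17 are taken as commercial; TBDPS = tert-butyldiphenylsilyl, TIPS = triisopropylsilyl.

**Route**

Step 1
Reactants: 1 (E)-5-methylhex-3-en-2-one
Product: 2 (E)-trimethyl[(5-methylhexa-1,3-dien-2-yl)oxy]silane
Conditions: LiN(i-Pr)2, THF, −78 °C; Me3SiCl
Reagents that add atoms: chlorotrimethylsilane, C[Si](C)(C)Cl
Why: Kinetic deprotonation of the methyl group (α′ position) and O-silylation should give the cross-conjugated silyl dienol ether (regioselective silyl enol ether formation); no stereocentre is formed.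

Step 2
Reactants: 2 (E)-trimethyl[(5-methylhexa-1,3-dien-2-yl)oxy]silane
Product: 3 (E)-6-methyl-1-(phenylsulfanyl)hept-4-en-3-one
Conditions: PhSCH2Cl, ZnBr2 (5 mol %), CH2Cl2, rt
Reagents that add atoms: chloromethyl phenyl sulfide, ClCSc1ccccc1
Why: ZnBr2 ionises the α-chloro sulfide to a thionium ion that is captured by the CH2 terminus of the silyl enol ether (Mukaiyama-type α-phenylthiomethylation), which installs the future exocyclic methylene carbon as a CH2SPh handle.

Step 3
Reactants: 3 (E)-6-methyl-1-(phenylsulfanyl)hept-4-en-3-one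
Product: 4 triisopropyl{[(2Z,4E)-6-methyl-1-(phenylsulfanyl)hepta-2,4-dien-3-yl]oxy}silane
Conditions: i-Pr3SiOTf, Et3N, CH2Cl2, 0 °C
Reagents that add atoms: triisopropylsilyl trifluoromethanesulfonate, CC(C)[Si](C(C)C)(C(C)C)OS(=O)(=O)C(F)(F)F
Why: Soft enolisation at the α′-CH2 (silyl enol ether formation) should give the 2-silyloxy diene as the thermodynamically preferred Z enol ether, the geometry that places CH2SPh outward in the s-cis diene, while the E alkene is untouched.

Step 4
Reactants: 5 (S)-5-(hydroxymethyl)furan-2(5H)-one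
Product: 6 (S)-5-{[(tert-butyldiphenylsilyl)oxy]methyl}furan-2(5H)-one
Conditions: t-BuPh2SiCl, imidazole, DMF, 0 °C to rt
Reagents that add atoms: tert-butyl(chloro)diphenylsilane, CC(C)(C)[Si](Cl)(c1ccccc1)c1ccccc1
Why: Silylation of the primary alcohol (silyl ether protection) leaves the C5 stereocentre untouched and gives a bulky group that shields one face of the butenolide.

Step 5
Reactants: 4 triisopropyl{[(2Z,4E)-6-methyl-1-(phenylsulfanyl)hepta-2,4-dien-3-yl]oxy}silane; 6 (S)-5-{[(tert-butyldiphenylsilyl)oxy]methyl}furan-2(5H)-one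
Product: 7 all-cis lactone cycloadduct
Conditions: 4 (1.5 equiv), BHT (cat.), toluene, 130 °C, sealed tube
Reagents that add atoms: none
Why: This is a thermal normal-electron-demand Diels–Alder reaction between the electron-rich 2-silyloxy diene 4 and butenolide 6, a concerted asynchronous suprafacial–suprafacial [4+2] process whose closest precedent is the addition of 2-silyloxy dienes to γ-substituted butenolides. It closes the cyclohexene ring C1–C6 in an intermolecular six-membered cycloaddition, forming C1–C2 and C3–C4 at once, while the lactone comes in as a temporary ring. C2 and C3 come out cis because the dienophile is a cyclic Z-alkene, and both are fixed in the absolute sense by approach of the diene to the butenolide face opposite the CH2OTBDPS group on C9. C4 (isopropyl) and C1 (CH2SPh) follow from the 4E and 2Z geometry of 4 together with the endo transition state (lactone carbonyl under the diene), which places both outward substituents cis to the lactone. Regioselectivity is needed and is secured by the silyloxy group on C6, which makes C1 the nucleophilic terminus that bonds to the β-carbon C2, reinforced by the ortho preference of the alkyl-substituted terminus C4 for the α-carbon C3. Endo selectivity is the weaker requirement and rests on secondary overlap with the lactone carbonyl.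

Step 6
Reactants: 7 all-cis lactone cycloadduct
Product: 8 lactol
Conditions: i-Bu2AlH (1.1 equiv), CH2Cl2, −78 °C; aqueous Rochelle salt
Reagents that add atoms: none
Why: Partial reduction of the γ-lactone to the lactol (the aluminium hemiacetal is stable at −78 °C) should leave the silyl enol ether, silyl ether and sulfide untouched; the new anomeric centre is immaterial.

Step 7
Reactants: 8 lactol
Product: 10 terminal alkyne carbinol, via trans-hydroxy-aldehyde 9 (not isolated)
Conditions: K2CO3, MeOH, rt (equilibration); then dimethyl (1-diazo-2-oxopropyl)phosphonate, 0 °C to rt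
Reagents that add atoms: dimethyl (1-diazo-2-oxopropyl)phosphonate, CC(=O)C(=[N+]=[N-])P(=O)(OC)OC
Why: The lactol opens to the hydroxy-aldehyde, whose C3 (α to CHO) should epimerise under base to the trans isomer 9 in which the C2, C3 and C4 substituents are all equatorial (the all-cis array cannot avoid a 1,3-diaxial contact), and Seyferth–Gilbert homologation with the Bestmann–Ohira reagent then turns the aldehyde into the alkyne, after which C3 can no longer epimerise.

Step 8
Reactants: 10 terminal alkyne carbinol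
Product: 11 propynyl carbinol
Conditions: n-BuLi (2.2 equiv), THF, −78 °C; MeI (1.1 equiv), −78 to 0 °C; H2O
Reagents that add atoms: iodomethane, CI
Why: Double deprotonation gives the alkoxide–acetylide, of which the carbon nucleophile should be methylated selectively (acetylide alkylation) because a lithium alkoxide is inert to MeI in THF at low temperature; no stereocentre is touched.

Step 9
Reactants: 11 propynyl carbinol; 12 (R)-2-methylbutanoic acid
Product: 13 C9 (R)-2-methylbutanoate
Conditions: DCC, DMAP (cat.), CH2Cl2, 0 °C to rt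
Reagents that add atoms: none
Why: Steglich esterification acylates the C9 hydroxyl without breaking the C9–O bond and without enolising the acid, so both stereocentres are retained, and the silyl enol ether keeps C6 masked.

Step 10
Reactants: 13 C9 (R)-2-methylbutanoate
Product: 15 C6 ketone with equatorial CH2SPh, via axial-CH2SPh ketone 14 (not isolated)
Conditions: HCl (2 M aq.), THF, rt; then DBU (0.2 equiv), PhSH (0.1 equiv), CH2Cl2, rt
Reagents that add atoms: none
Why: Acid hydrolysis of the silyl enol ether (C-protonation at C5, then desilylation) unmasks the C6 ketone, and base then equilibrates the α-centre C1, by enolisation or reversible thiolate elimination and re-addition, from the axial CH2SPh set by the cycloaddition to the more stable equatorial one (α-epimerisation of a ketone).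

Step 11
Reactants: 15 C6 ketone with equatorial CH2SPh
Product: 16 C6 axial alcohol
Conditions: LiBH(s-Bu)3, THF, −78 °C; H2O
Reagents that add atoms: none
Why: The bulky hydride should attack the 2-substituted cyclohexanone (all four ring substituents equatorial) from the equatorial direction, giving the axial C6 alcohol cis to CH2SPh (diastereoselective ketone reduction), and the ester is not reduced at −78 °C.

Step 12
Reactants: 16 C6 axial alcohol; 17 (E)-3-methylpent-2-enoic acid
Product: 18 diester sulfide
Conditions: DCC, DMAP (cat.), CH2Cl2, rt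
Reagents that add atoms: none
Why: Steglich esterification of the axial alcohol proceeds with retention at C6, and the mild conditions should keep the E geometry and conjugation of the enoate.

Step 13
Reactants: 18 diester sulfide
Product: 20 exocyclic methylene diester, via sulfoxide 19 (not isolated)
Conditions: m-CPBA (1.0 equiv), CH2Cl2, −78 °C; aqueous work-up; then toluene, 110 °C
Reagents that add atoms: none
Why: Chemoselective S-oxidation followed by thermal syn-elimination of the sulfoxide (sulfoxide pyrolysis) should give the exocyclic C1=CH2 regiospecifically, since the only β-hydrogen is on C1.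

Step 14
Reactants: 20 exocyclic methylene diester
Product: 21 primary alcohol
Conditions: HF·pyridine, pyridine, THF, 0 °C to rt
Reagents that add atoms: none
Why: Fluoride cleavage of the primary silyl ether (desilylation) in a weakly acidic medium should suppress acyl migration from O9 to the freed C8 hydroxyl.

Step 15
Reactants: 21 primary alcohol
Product: 22 α-acyloxy aldehyde
Conditions: Dess–Martin periodinane, CH2Cl2, 0 °C to rt
Reagents that add atoms: none
Why: Dess–Martin oxidation gives the aldehyde under non-basic conditions that should not epimerise C9; the crude aldehyde is used directly.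

Step 16
Reactants: 22 α-acyloxy aldehyde
Product: 23 CNP0196246.3
Conditions: [Rh(cod)2]BF4 (10 mol %), rac-BINAP (10 mol %), H2 (catalyst activation) then Ar, CH2Cl2, rt
Reagents that add atoms: none
Why: Oxidative addition of the cationic monovalent rhodium complex into the aldehyde C–H bond, syn insertion of the alkyne into Rh–H and C–C reductive elimination (intramolecular hydroacylation of a 5-alkynal) should close the cyclopentanone between C8 and C7 and place H cis to the carbonyl, which is the required E-ethylidene.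

**Compound list**

1 | (E)-5-methylhex-3-en-2-one | CC(=O)/C=C/C(C)C | starting material
2 | (E)-trimethyl[(5-methylhexa-1,3-dien-2-yl)oxy]silane | C=C(O[Si](C)(C)C)/C=C/C(C)C | intermediate
3 | (E)-6-methyl-1-(phenylsulfanyl)hept-4-en-3-one | O=C(CCSc1ccccc1)/C=C/C(C)C | intermediate
4 | triisopropyl{[(2Z,4E)-6-methyl-1-(phenylsulfanyl)hepta-2,4-dien-3-yl]oxy}silane | CC(C)/C=C/C(O[Si](C(C)C)(C(C)C)C(C)C)=C/CSc1ccccc1 | intermediate
5 | (S)-5-(hydroxymethyl)furan-2(5H)-one | O=C1C=C[C@@H](CO)O1 | starting material
6 | (S)-5-{[(tert-butyldiphenylsilyl)oxy]methyl}furan-2(5H)-one | O=C1C=C[C@@H](CO[Si](c2ccccc2)(c2ccccc2)C(C)(C)C)O1 | intermediate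
7 | all-cis lactone cycloadduct: 3-(TBDPS-oxymethyl)-7-isopropyl-4-(phenylsulfanylmethyl)-5-(TIPS-oxy)-3a,4,7,7a-tetrahydroisobenzofuran-1(3H)-one; H-3a/H-4/H-7/H-7a all cis; H-3 trans to H-3a | c1ccccc1SC[C@@H]2[C@H]3[C@H](C(=O)O[C@@H]3CO[Si](c4ccccc4)(c5ccccc5)C(C)(C)C)[C@H](C(C)C)C=C2O[Si](C(C)C)(C(C)C)C(C)C | intermediate
8 | lactol of 7 (1-hydroxy-1,3,3a,4,7,7a-hexahydroisobenzofuran; anomer mixture; other centres as in 7) | c1ccccc1SC[C@@H]2[C@H]3[C@H](C(O)O[C@@H]3CO[Si](c4ccccc4)(c5ccccc5)C(C)(C)C)[C@H](C(C)C)C=C2O[Si](C(C)C)(C(C)C)C(C)C | intermediate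
9 | trans-hydroxy-aldehyde: open form epimerised at C3; CHO trans to the isopropyl group on C4 and to the (S)-CH(OH)CH2OTBDPS chain on C2; CH2SPh on C1 cis to that chain; OTIPS on C6 | c1ccccc1SC[C@@H]2[C@H]([C@H](O)CO[Si](c3ccccc3)(c4ccccc4)C(C)(C)C)[C@@H](C=O)[C@H](C(C)C)C=C2O[Si](C(C)C)(C(C)C)C(C)C | intermediate
10 | terminal alkyne carbinol: as 9 with ethynyl in place of CHO | c1ccccc1SC[C@@H]2[C@H]([C@H](O)CO[Si](c3ccccc3)(c4ccccc4)C(C)(C)C)[C@@H](C#C)[C@H](C(C)C)C=C2O[Si](C(C)C)(C(C)C)C(C)C | intermediate
11 | propynyl carbinol: as 10 with prop-1-ynyl on C3 | c1ccccc1SC[C@@H]2[C@H]([C@H](O)CO[Si](c3ccccc3)(c4ccccc4)C(C)(C)C)[C@@H](C#CC)[C@H](C(C)C)C=C2O[Si](C(C)C)(C(C)C)C(C)C | intermediate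
12 | (R)-2-methylbutanoic acid | CC[C@@H](C)C(O)=O | starting material
13 | C9 (R)-2-methylbutanoate of 11 | c1ccccc1SC[C@@H]2[C@H]([C@H](OC(=O)[C@H](C)CC)CO[Si](c3ccccc3)(c4ccccc4)C(C)(C)C)[C@@H](C#CC)[C@H](C(C)C)C=C2O[Si](C(C)C)(C(C)C)C(C)C | intermediate
14 | C6 ketone with axial CH2SPh (C1 as formed in the cycloaddition; cis to the C2 chain) | c1ccccc1SC[C@@H]2[C@H]([C@H](OC(=O)[C@H](C)CC)CO[Si](c3ccccc3)(c4ccccc4)C(C)(C)C)[C@@H](C#CC)[C@H](C(C)C)CC2=O | intermediate
15 | C6 ketone with equatorial CH2SPh (C1 epimer of 14; all four ring substituents equatorial) | c1ccccc1SC[C@H]2[C@H]([C@H](OC(=O)[C@H](C)CC)CO[Si](c3ccccc3)(c4ccccc4)C(C)(C)C)[C@@H](C#CC)[C@H](C(C)C)CC2=O | intermediate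
16 | C6 axial alcohol (OH cis to CH2SPh on C1) | c1ccccc1SC[C@H]2[C@H]([C@H](OC(=O)[C@H](C)CC)CO[Si](c3ccccc3)(c4ccccc4)C(C)(C)C)[C@@H](C#CC)[C@H](C(C)C)C[C@H]2O | intermediate
17 | (E)-3-methylpent-2-enoic acid | CC/C(C)=C/C(O)=O | starting material
18 | diester sulfide: C6 (E)-3-methylpent-2-enoate of 16 | c1ccccc1SC[C@H]2[C@H]([C@H](OC(=O)[C@H](C)CC)CO[Si](c3ccccc3)(c4ccccc4)C(C)(C)C)[C@@H](C#CC)[C@H](C(C)C)C[C@H]2OC(=O)/C=C(\C)CC | intermediate
19 | sulfoxide of 18 (mixture at sulfur) | c1ccccc1S(=O)C[C@H]2[C@H]([C@H](OC(=O)[C@H](C)CC)CO[Si](c3ccccc3)(c4ccccc4)C(C)(C)C)[C@@H](C#CC)[C@H](C(C)C)C[C@H]2OC(=O)/C=C(\C)CC | intermediate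
20 | exocyclic methylene diester with C8 OTBDPS | C=C1[C@H]([C@H](OC(=O)[C@H](C)CC)CO[Si](c2ccccc2)(c3ccccc3)C(C)(C)C)[C@@H](C#CC)[C@H](C(C)C)C[C@H]1OC(=O)/C=C(\C)CC | intermediate
21 | primary alcohol (C8 OH) | C=C1[C@H]([C@H](OC(=O)[C@H](C)CC)CO)[C@@H](C#CC)[C@H](C(C)C)C[C@H]1OC(=O)/C=C(\C)CC | intermediate
22 | α-acyloxy aldehyde (C8 CHO; a 5-alkynal) | C=C1[C@H]([C@H](OC(=O)[C@H](C)CC)C=O)[C@@H](C#CC)[C@H](C(C)C)C[C@H]1OC(=O)/C=C(\C)CC | intermediate
23 | CNP0196246.3: trans-fused (E)-1-ethylidene-7-isopropyl-4-methylidene-2-oxooctahydro-1H-indene-3,5-diyl 3-[(R)-2-methylbutanoate] 5-[(E)-3-methylpent-2-enoate] | C=C1[C@H]2[C@@H](/C(=C\C)C(=O)[C@H]2OC(=O)[C@H](C)CC)[C@H](C(C)C)C[C@H]1OC(=O)/C=C(\C)CC | target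

**Summary**

Total step count: 16. Longest linear sequence: 15 steps (from 1 through steps 1–3 and 5–16).

Steps most likely to fail:

Step 5. The cycloaddition may be too slow at a temperature the diene tolerates, and endo selectivity (which sets C4) may erode at the temperature needed. Fallback, from 6 back to 7: butenolide 6 would be brominated (Br2, CH2Cl2, 0 °C) to the trans-dibromolactone F1 and dehydrobrominated with Et3N to the 3-bromobutenolide F2, a much more reactive dienophile. It should add diene 4 below 80 °C with the same regio- and facial sense and the lactone carbonyl endo, giving the α-bromolactone cycloadduct F3. Radical debromination (Bu3SnH, AIBN cat., toluene, 80 °C) should then return lactone 7; either C3 epimer would serve, because C3 is equilibrated in step 7.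

Step 7. The cis-hydroxy-aldehyde may be homologated faster than it epimerises, or the lactol may open too slowly, so that the cis-alkyne is carried forward. Fallback, from 7 back to 11, with the epimerisation done as a separate step on an acyclic aldehyde: lactone 7 would be opened with MeNH(OMe)·HCl and Me3Al to the hydroxy Weinreb amide F4, which would be silylated (Et3SiOTf, 2,6-lutidine) to the triethylsilyl ether F5. Reduction with i-Bu2AlH at −78 °C would give the cis-aldehyde F6, and DBU in CH2Cl2 would equilibrate it to the all-equatorial trans-aldehyde F7. Bestmann–Ohira homologation would give the terminal alkyne F8, n-BuLi then MeI the propynyl compound F9, and PPTS in MeOH would remove the triethylsilyl group to give 11.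

Step 16. The acyl rhodium hydride from the α-acyloxy aldehyde may lose CO before the alkyne inserts. Fallback, from 22 back to 23: aldehyde 22 would be cyclised by nickel-catalysed reductive coupling of aldehyde and alkyne (Ni(cod)2 as zerovalent nickel source, PBu3, Et3SiH, THF), a syn addition across the alkyne that gives the same ethylidene geometry, to the silyl-protected allylic alcohol F10. Desilylation with HF·pyridine would give the allylic alcohol F11, and Dess–Martin oxidation would give 23.

**Further compounds**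

F1 | step 5 | trans-3,4-dibromo-5-(TBDPS-oxymethyl)dihydrofuran-2(3H)-one (C-3/C-4 configuration immaterial) | O=C1C(Br)C(Br)[C@@H](CO[Si](c2ccccc2)(c2ccccc2)C(C)(C)C)O1
F2 | step 5 | (S)-3-bromo-5-{[(tert-butyldiphenylsilyl)oxy]methyl}furan-2(5H)-one | O=C1C(Br)=C[C@@H](CO[Si](c2ccccc2)(c2ccccc2)C(C)(C)C)O1
F3 | step 5 | 7a-bromo analogue of cycloadduct 7 (Br on C3 in place of H) | c1ccccc1SC[C@@H]2[C@H]3[C@](Br)(C(=O)O[C@@H]3CO[Si](c4ccccc4)(c5ccccc5)C(C)(C)C)[C@H](C(C)C)C=C2O[Si](C(C)C)(C(C)C)C(C)C
F4 | step 7 | hydroxy Weinreb amide from 7 (C3 cis to both neighbours) | c1ccccc1SC[C@@H]2[C@H]([C@H](O)CO[Si](c3ccccc3)(c4ccccc4)C(C)(C)C)[C@H](C(=O)N(C)OC)[C@H](C(C)C)C=C2O[Si](C(C)C)(C(C)C)C(C)C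
F5 | step 7 | O9 triethylsilyl ether of F4 | c1ccccc1SC[C@@H]2[C@H]([C@H](O[Si](CC)(CC)CC)CO[Si](c3ccccc3)(c4ccccc4)C(C)(C)C)[C@H](C(=O)N(C)OC)[C@H](C(C)C)C=C2O[Si](C(C)C)(C(C)C)C(C)C
F6 | step 7 | cis-aldehyde (CHO on C3 cis to both neighbours) | c1ccccc1SC[C@@H]2[C@H]([C@H](O[Si](CC)(CC)CC)CO[Si](c3ccccc3)(c4ccccc4)C(C)(C)C)[C@H](C=O)[C@H](C(C)C)C=C2O[Si](C(C)C)(C(C)C)C(C)C
F7 | step 7 | trans-aldehyde (C3 epimer of F6) | c1ccccc1SC[C@@H]2[C@H]([C@H](O[Si](CC)(CC)CC)CO[Si](c3ccccc3)(c4ccccc4)C(C)(C)C)[C@@H](C=O)[C@H](C(C)C)C=C2O[Si](C(C)C)(C(C)C)C(C)C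
F8 | step 7 | terminal alkyne with O9 triethylsilyl ether | c1ccccc1SC[C@@H]2[C@H]([C@H](O[Si](CC)(CC)CC)CO[Si](c3ccccc3)(c4ccccc4)C(C)(C)C)[C@@H](C#C)[C@H](C(C)C)C=C2O[Si](C(C)C)(C(C)C)C(C)C
F9 | step 7 | propynyl compound with O9 triethylsilyl ether | c1ccccc1SC[C@@H]2[C@H]([C@H](O[Si](CC)(CC)CC)CO[Si](c3ccccc3)(c4ccccc4)C(C)(C)C)[C@@H](C#CC)[C@H](C(C)C)C=C2O[Si](C(C)C)(C(C)C)C(C)C
F10 | step 16 | C8 triethylsilyl ether of the allylic alcohol (C8 either epimer; E-ethylidene) | C=C1[C@H]2[C@@H](/C(=C\C)C(O[Si](CC)(CC)CC)[C@H]2OC(=O)[C@H](C)CC)[C@H](C(C)C)C[C@H]1OC(=O)/C=C(\C)CC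
F11 | step 16 | C8 allylic alcohol (C8 either epimer; E-ethylidene) | C=C1[C@H]2[C@@H](/C(=C\C)C(O)[C@H]2OC(=O)[C@H](C)CC)[C@H](C(C)C)C[C@H]1OC(=O)/C=C(\C)CC
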